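**Retrosynthetic overview**
1. Target ⇐ methyl Grignard addition to the C3′ cyclopentanone of a spiro cis-hydrindanone ketol (last stereocentre, convex-face attack).
2. Spiro ketol ⇐ key step: a SmI2-generated ketyl (carbonyl carbon used as a nucleophile) adds 6-endo to the β-carbon of a 2-substituted cyclopentenone. This forges C6′–C7′, the cyclohexane ring, the C7′ carbinol and both ring-fusion centres.
3. Cyclisation substrate ⇐ two C-alkylations at C4 of a dearomatised acylphloroglucinol: chloroacetone first, then 2-(bromomethyl)cyclopent-2-enone (Morita–Baylis–Hillman derived), entering anti to the prenyl group.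
4. Dearomatised core ⇐ palladium-catalysed asymmetric dearomative prenylation (sets C6) of the Friedel–Crafts product of 2-methylphloroglucinol and (S)-2-methylbutanoic acid.
5. Ring order: benzene ring → cyclohexanetrione (by dearomatisation) → cyclopentenone brought in intact → spiro cyclohexane (key step); no ring is formed afterwards.

Locants used in all names: core C1–C6 with the acyl group on C2, the methyl/prenyl pair on C6 and the later spiro carbon C4 (C1, C3, C5 oxygenated). Terpenoid carbons: C1′ (CH2 on C4), C2′ and C6′ (ring-fusion CH), C3′ (five-ring carbonyl/carbinol carbon), C4′ and C5′ (five-ring CH2), C7′ (six-ring carbinol carbon), C8′ (second CH2 on C4).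
Assumption: the six starting materials are bought as catalogue chemicals, the acid as its (S)-enantiomer.

**Step 1**
Reactants: 1 (S)-2-methylbutanoic acid; 2 2-methylphloroglucinol (2-methylbenzene-1,3,5-triol)
Product: 4 (S)-2-methyl-1-(2,4,6-trihydroxy-3-methylphenyl)butan-1-one, via (S)-2-methylbutanoyl chloride 3 (not isolated)
Conditions: 1, (COCl)2, cat. DMF, CH2Cl2, 0 °C to rt; then 2, AlCl3 (3.5 equiv), PhNO2–CH2Cl2, 0 °C to rt; 1 M HCl
Reagents that add atoms: none
Why: Friedel–Crafts C-acylation in which the acid chloride made in situ acylates one of the two equivalent free ring carbons of the electron-rich triol, the ortho-hydroxy ketone is deactivated as its aluminium chelate so that monoacylation stops, and at or below room temperature the α-stereocentre of the acyl group is carried through unchanged (no new stereocentre).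

**Step 2**
Reactants: 4 acyl methylphloroglucinol; 5 prenyl acetate (3-methylbut-2-en-1-yl acetate)
Product: 6 (6R)-6-methyl-2-[(2S)-2-methylbutanoyl]-6-(3-methylbut-2-en-1-yl)cyclohexane-1,3,5-trione (dienol form, C4 still CH)
Conditions: Pd2(dba)3·CHCl3 (2.5 mol%), DACH-phenyl Trost ligand (7.5 mol%, the enantiomer that gives the 6R product), Et3N (1.0 equiv), 5 (1.0 equiv), CH2Cl2, 0 °C to rt
Reagents that add atoms: none
Why: Asymmetric Tsuji–Trost allylic alkylation run as a dearomatisation, in which the phloroglucinolate attacks the unsubstituted terminus of the π-prenyl complex of divalent palladium (linear product), C-alkylation at the methyl-bearing carbon gives the non-aromatic but strongly acidic enol-trione (the gem-dialkylation mode of C-alkylated phloroglucinols), and the chiral pocket of the Trost ligand selects the face of that prochiral carbon to give 6R; the sense of induction is to be determined in the first run, which settles the choice of ligand enantiomer.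

**Step 3**
Reactants: 6 dearomatised enol-trione; 7 chloroacetone (1-chloropropan-2-one)
Product: 8 (6R)-6-methyl-2-[(2S)-2-methylbutanoyl]-6-(3-methylbut-2-en-1-yl)-4-(2-oxopropyl)cyclohexane-1,3,5-trione (dienol form)
Conditions: K2CO3 (1.1 equiv), KI (10 mol%), MeOH–H2O, 0 °C to rt
Reagents that add atoms: none
Why: SN2 C-alkylation of the vinylogous-acid anion of 6 at C4, its only unsubstituted nucleophilic carbon, by the α-halo ketone (iodide-catalysed Finkelstein activation), the aqueous medium favouring C- over O-alkylation; no stereocentre is created because C4 stays enolised.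

**Step 4**
Reactants: 9 cyclopent-2-en-1-one; 10 formaldehyde (37% aqueous solution)
Product: 11 2-(hydroxymethyl)cyclopent-2-en-1-one
Conditions: Bu3P (10 mol%), CHCl3–MeOH, rt
Reagents that add atoms: none
Why: Morita–Baylis–Hillman reaction in which the phosphine adds to the enone, the phosphonium enolate is hydroxymethylated at the α-carbon and the catalyst is eliminated; no stereocentre.

**Step 5**
Reactants: 11 2-(hydroxymethyl)cyclopent-2-en-1-one
Product: 12 2-(bromomethyl)cyclopent-2-en-1-one
Conditions: PBr3 (0.4 equiv), Et2O, 0 °C; used at once
Reagents that add atoms: phosphorus tribromide, BrP(Br)Br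
Why: Bromination of the primary allylic alcohol by SN2-type displacement of its phosphite ester at 0 °C, which leaves the enone untouched.

**Step 6**
Reactants: 8 C4-acetonyl enol-trione; 12 2-(bromomethyl)cyclopent-2-en-1-one
Product: 13 (4R,6R)-6-methyl-2-[(2S)-2-methylbutanoyl]-6-(3-methylbut-2-en-1-yl)-4-[(5-oxocyclopent-1-en-1-yl)methyl]-4-(2-oxopropyl)cyclohexane-1,3,5-trione (enol form)
Conditions: K2CO3 (1.1 equiv), THF–H2O (1:1), slow addition of 12, 0 °C to rt; dilute citric acid work-up; chromatography
Reagents that add atoms: none
Why: SN2 C-alkylation of the hindered C4 carbon of the anion of 8 at the primary allylic CH2Br (SN2′ attack at the ring carbon would have to form a quaternary–tertiary bond) creates the C4 quaternary centre, and the electrophile approaches the flat core anion on the face carrying the small C6 methyl group, anti to the prenyl chain (1,3-induction), so that C1′ is cis to methyl and the acetonyl group cis to prenyl (4R); the minor C4 epimer and O-alkylated material are removed by chromatography.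

**Step 7**
Reactants: 13 dialkylated trione
Product: 15 spiro ketol (4R,6R,2′S,6′S,7′R): the core of 13 spiro-fused at C4 to a cis-fused hydrindane (six-ring C4–C1′–C2′–C6′–C7′–C8′; five-ring C2′–C3′–C4′–C5′–C6′) with a C3′ ketone and a C7′ methyl carbinol, via lithium enolate 14 (not isolated)
Conditions: LiN(SiMe3)2 (1.0 equiv), THF, −78 °C; then SmI2 (2.5 equiv, 0.1 M in THF), t-BuOH (2 equiv), −78 to −20 °C; sat. aq. NH4Cl
Reagents that add atoms: none
Why: Proposed new method: with the acidic core masked as its lithium enolate (so that it is neither reduced nor a proton source), SmI2 held at the O3/acyl-oxygen chelate transfers an electron to the nearby C7′ ketone, whose ketyl carbon (a hydroxyalkyl-anion, d1 synthon) attacks the normally electrophilic β-carbon C6′ of the enone in a 6-endo radical addition (5-exo attack at C2′ would give an unstabilised radical), a second electron gives the C2′=C3′ enolate, which t-BuOH protonates from the face opposite the new ring (cis fusion); in the chair transition state trivalent samarium bridges the ketyl oxygen and O3, which puts O7′ axial and syn to C3 with the C7′ methyl and C5′ equatorial and so relays C4 to C7′ (R), C6′ (S) and C2′ (S); the closest known reactions are SmI2 ketyl–olefin reductive cyclisations of ketones onto enoates and enones and the 6-endo cyclisations of carbon radicals onto 2-alkylcycloalk-2-enones that give cis-fused bicyclic ketones.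

**Step 8**
Reactants: 15 spiro ketol
Product: 16 target (4R,6R,2′S,3′R,6′S,7′R,2″S): 15 with the C3′ ketone converted into a methyl carbinol
Conditions: MeMgBr (5 equiv), THF, −78 to 0 °C; sat. aq. NH4Cl
Reagents that add atoms: methylmagnesium bromide, C[Mg]Br
Why: Grignard 1,2-addition in which two equivalents are consumed by the enol and the tertiary alcohol, the core (as its magnesium enolate) and the C5 ketone flanked by two quaternary carbons do not react, and a third equivalent adds to the cyclopentanone from the convex face of the cis-hydrindanone, anti to C1′ and to the C7′ alkoxide, placing the new methyl cis to the ring-fusion hydrogens (3′R).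

**Compound list**
1 | (S)-2-methylbutanoic acid | CC[C@H](C)C(=O)O | starting material
2 | 2-methylphloroglucinol (2-methylbenzene-1,3,5-triol) | Cc1c(O)cc(O)cc1O | starting material
3 | (S)-2-methylbutanoyl chloride (not isolated) | CC[C@H](C)C(=O)Cl | intermediate
4 | (S)-2-methyl-1-(2,4,6-trihydroxy-3-methylphenyl)butan-1-one | CC[C@H](C)C(=O)c1c(O)cc(O)c(C)c1O | intermediate
5 | prenyl acetate (3-methylbut-2-en-1-yl acetate) | CC(=O)OCC=C(C)C | starting material
6 | (6R)-6-methyl-2-[(2S)-2-methylbutanoyl]-6-(3-methylbut-2-en-1-yl)cyclohexane-1,3,5-trione, dienol form | CC[C@H](C)C(=O)C1=C(O)[C@@](C)(CC=C(C)C)C(=O)C=C1O | intermediate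
7 | chloroacetone | CC(=O)CCl | starting material
8 | (6R)-6-methyl-2-[(2S)-2-methylbutanoyl]-6-(3-methylbut-2-en-1-yl)-4-(2-oxopropyl)cyclohexane-1,3,5-trione, dienol form | CC[C@H](C)C(=O)C1=C(O)[C@@](C)(CC=C(C)C)C(=O)C(CC(C)=O)=C1O | intermediate
9 | cyclopent-2-en-1-one | O=C1CCC=C1 | starting material
10 | formaldehyde | C=O | starting material
11 | 2-(hydroxymethyl)cyclopent-2-en-1-one | O=C1CCC=C1CO | intermediate
12 | 2-(bromomethyl)cyclopent-2-en-1-one | O=C1CCC=C1CBr | intermediate
13 | (4R,6R)-6-methyl-2-[(2S)-2-methylbutanoyl]-6-(3-methylbut-2-en-1-yl)-4-[(5-oxocyclopent-1-en-1-yl)methyl]-4-(2-oxopropyl)cyclohexane-1,3,5-trione, enol form | CC[C@H](C)C(=O)C1=C(O)[C@@](C)(CC=C(C)C)C(=O)[C@](CC(C)=O)(CC2=CCCC2=O)C1=O | intermediate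
14 | lithium enolate of 13 (not isolated) | [Li+].CC[C@H](C)C(=O)C1=C([O-])[C@@](C)(CC=C(C)C)C(=O)[C@](CC(C)=O)(CC2=CCCC2=O)C1=O | intermediate
15 | spiro ketol (4R,6R,2′S,6′S,7′R): cis-hydrindan-3′-one with C7′ methyl carbinol, spiro at C4 of the core | CC[C@H](C)C(=O)C1=C(O)[C@@](C)(CC=C(C)C)C(=O)[C@]2(C[C@H]3[C@H](CCC3=O)[C@](C)(O)C2)C1=O | intermediate
16 | target | CC[C@H](C)C(=O)C1=C(O)[C@@](C)(CC=C(C)C)C(=O)[C@]2(C[C@H]3[C@H](CC[C@@]3(C)O)[C@](C)(O)C2)C1=O | target

**Step count and risks**
Total steps: 8. Longest linear sequence: 6 (steps 1, 2, 3, 6, 7, 8); the two-step branch (steps 4 and 5) joins at step 6.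

The three steps most likely to fail:

Step 7 (key reductive cyclisation). Simple 1,4-reduction of the enone, electron transfer to the C5 ketone, or loss of the chelation relay from C4 to C7′ could defeat it. The fallback sets out from 13 and comes back at 15. Iodotrimethylsilane made in situ (Me3SiCl, NaI, MeCN, −40 °C, buffered with hexamethyldisilazane) adds iodide to the enone β-carbon and, after aqueous work-up, gives the β-iodo ketone F4. Its lithium salt is then closed with SmI2 and 1 mol% NiI2 in THF at −78 °C in a samarium Barbier reaction: the carbon–iodine bond is reduced to a C6′ organosamarium that adds to the C7′ ketone. C2′ is epimerisable and settles in the cis-fused ketol 15.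

Step 2 (dearomative prenylation). The free ring CH may compete with the methyl-bearing carbon, and the level of enantioselectivity on a phloroglucinolate is unproven. The fallback sets out from 4 and comes back at 6. NBS (CH2Cl2, −20 °C) brominates the only free ring carbon to give the bromophenol F1. The same palladium-catalysed prenylation with 5 can then dearomatise only at the methyl-bearing carbon and gives the bromo trione F2. Zinc dust in acetic acid removes the bromine and returns 6.

Step 6 (C4 quaternary centre). O-alkylation and a low or reversed facial preference at C4 are the concerns, since methyl and prenyl differ only modestly. The fallback sets out from 6 and comes back at 13. The order of the two C4 alkylations is reversed: 6 is alkylated first with bromide 12 to give the enol trione F3, and then with chloroacetone 7. The group that enters last, and with it the sense of 1,3-induction at C4, is thereby exchanged. Whichever order delivers (4R)-13 as the major epimer is kept.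

**Further compounds**
F1 | step 2 | (S)-1-(3-bromo-2,4,6-trihydroxy-5-methylphenyl)-2-methylbutan-1-one | CC[C@H](C)C(=O)c1c(O)c(Br)c(O)c(C)c1O
F2 | step 2 | (6R)-4-bromo-6-methyl-2-[(2S)-2-methylbutanoyl]-6-(3-methylbut-2-en-1-yl)cyclohexane-1,3,5-trione, dienol form | CC[C@H](C)C(=O)C1=C(O)[C@@](C)(CC=C(C)C)C(=O)C(Br)=C1O
F3 | step 6 | (6R)-6-methyl-2-[(2S)-2-methylbutanoyl]-6-(3-methylbut-2-en-1-yl)-4-[(5-oxocyclopent-1-en-1-yl)methyl]cyclohexane-1,3,5-trione, dienol form | CC[C@H](C)C(=O)C1=C(O)[C@@](C)(CC=C(C)C)C(=O)C(CC2=CCCC2=O)=C1O
F4 | step 7 | (4R,6R)-4-[(2-iodo-5-oxocyclopentyl)methyl]-6-methyl-2-[(2S)-2-methylbutanoyl]-6-(3-methylbut-2-en-1-yl)-4-(2-oxopropyl)cyclohexane-1,3,5-trione, enol form, cyclopentane centres unassigned | CC[C@H](C)C(=O)C1=C(O)[C@@](C)(CC=C(C)C)C(=O)[C@](CC(C)=O)(CC2C(I)CCC2=O)C1=O
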